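The retrosynthesis first removes the C3 aroyl group, the C7 prenyl group (C7–C bond, via allyl), the C1 prenyl group, the C2 oxygen and the two C8 methyls, which leaves a 4-methoxy-5-alkylbicyclo[3.3.1]non-3-ene-7,9-dione.
The core is then cut at C1–C8 together with a throw-away C8–C9 bond (a C8 carbene added across the C9=C1 enol ether of a 6,6-disubstituted 1,5-dimethoxycyclohexa-1,4-diene), and last at C5–chain and C5–C6 (two alkylations of the diene).
The feature that allows this: in ring A (C1–C5, C9) C5 lies between the oxygenated C4 and C9, and before ring B exists this ring has a mirror plane through C5 and C2; C8 is one bond from both C1 and C9, so it can arrive as the carbene of a C5-bound C6–C7–C8 diazoacetonyl arm.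
Forward order: chain bromide (steps 1–6), diene dialkylation and diazo ketone (7–10), ring B plus cyclopropane (11), acid opening to the ring A/ring B dione (12), then C8 methyls, C2 oxygen, C1 prenyl, C7 prenyl, C3 aroyl and deprotection (13–25).
Stereochemistry: the chain carbinol comes from a D-proline α-aminoxylation, the E-alkene from the Horner–Wadsworth–Emmons step, C5 and C1 from the copper–bis(oxazoline) choice between the two enol ethers, and C7 from exo-face radical allylation.

Key step: step 11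

Assumption: the (S,S)-tert-butyl bis(oxazoline) ligand is taken to direct the carbene to the enol ether that gives 15 as drawn; if the sense of induction is opposite, the (R,R) ligand is used in the same step.
Conventions: TBS = tert-butyldimethylsilyl; "chain" = (2E,4S)-4-(TBS-oxy)-3,7-dimethylocta-2,6-dien-1-yl; core locants C1–C9 follow the target; "exo" at C7 or C8 means pointing away from ring A.

Step 1
Reactants: 1 6-methylhept-5-en-2-one
Product: 2 (3S)-6-methyl-3-(N-phenylaminooxy)hept-5-en-2-one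
Conditions: PhNO added slowly to excess 1, D-proline (20 mol %), DMSO, rt
Reagents that add atoms: nitrosobenzene, O=Nc1ccccc1
Why: Proline-catalysed α-aminoxylation (O-selective nitroso aldol reaction), in which the more substituted enamine attacks the nitroso oxygen held on one face by a hydrogen bond from the D-proline carboxylic acid, so C3 should form as S and oxygenation should occur at the methylene, not the methyl, side.

Step 2
Reactants: 2 (3S)-6-methyl-3-(N-phenylaminooxy)hept-5-en-2-one
Product: 3 (3S)-3-hydroxy-6-methylhept-5-en-2-one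
Conditions: Zn dust, AcOH/THF, 0 °C
Reagents that add atoms: none
Why: Reductive N–O cleavage by zinc in acetic acid, where the weak N–O bond is the most easily reduced bond, so the α-ketol should be released without touching the ketone, the alkene or the stereocentre.

Step 3
Reactants: 3 (3S)-3-hydroxy-6-methylhept-5-en-2-one
Product: 4 (3S)-3-(TBS-oxy)-6-methylhept-5-en-2-one
Conditions: TBSCl, imidazole, DMF, 0 °C to rt
Reagents that add atoms: tert-butyldimethylsilyl chloride, CC(C)(C)[Si](C)(C)Cl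
Why: Imidazole-promoted silylation of a secondary alcohol; the TBS ether is chosen because it should survive t-BuLi, the carbenoid, catalytic acid, enolates, radicals and metathesis, and leave with fluoride at the end.

Step 4
Reactants: 4 (3S)-3-(TBS-oxy)-6-methylhept-5-en-2-one
Product: 5 ethyl (2E,4S)-4-(TBS-oxy)-3,7-dimethylocta-2,6-dienoate
Conditions: (EtO)2P(O)CH2CO2Et, NaH, THF, 0 °C to rt (anion preformed)
Reagents that add atoms: triethyl phosphonoacetate, CCOC(=O)CP(=O)(OCC)OCC
Why: Horner–Wadsworth–Emmons olefination of a methyl ketone, in which the stabilised phosphonate anion places the ester trans to the larger silyloxy-branched substituent (E) and is too weakly basic to epimerise the α-silyloxy centre.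

Step 5
Reactants: 5 ethyl (2E,4S)-4-(TBS-oxy)-3,7-dimethylocta-2,6-dienoate
Product: 6 (2E,4S)-4-(TBS-oxy)-3,7-dimethylocta-2,6-dien-1-ol
Conditions: i-Bu2AlH, CH2Cl2, −78 °C
Reagents that add atoms: none
Why: 1,2-Reduction of an enoate by an aluminium hydride gives the allylic alcohol and leaves the alkenes and the silyl ether alone.

Step 6
Reactants: 6 (2E,4S)-4-(TBS-oxy)-3,7-dimethylocta-2,6-dien-1-ol
Product: 7 (2E,4S)-1-bromo-4-(TBS-oxy)-3,7-dimethylocta-2,6-diene
Conditions: CBr4, PPh3, CH2Cl2, 0 °C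
Reagents that add atoms: tetrabromomethane, BrC(Br)(Br)Br
Why: Appel bromination, an SN2 displacement of the alkoxyphosphonium by bromide under neutral conditions, should give the primary allylic bromide without allylic transposition.

Step 7
Reactants: 8 1,5-dimethoxycyclohexa-1,4-diene; 9 (S)-2-methyloxirane
Product: 10 (2S)-1-(2,6-dimethoxycyclohexa-2,5-dien-1-yl)propan-2-ol
Conditions: t-BuLi, THF, −78 °C; then 9, −78 to 0 °C
Reagents that add atoms: none
Why: Lithiation of the doubly allylic CH2 between the methoxy groups and SN2 opening of the epoxide at its CH2 end (cyclohexadienyl anion alkylation at the central carbon); the carbinol centre is carried over from 9 and serves only to keep 10 and 11 single diastereomers until it is oxidised in step 9.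

Step 8
Reactants: 10 (2S)-1-(2,6-dimethoxycyclohexa-2,5-dien-1-yl)propan-2-ol; 7 (2E,4S)-1-bromo-4-(TBS-oxy)-3,7-dimethylocta-2,6-diene
Product: 11 (2S)-1-[1-(chain)-2,6-dimethoxycyclohexa-2,5-dien-1-yl]propan-2-ol
Conditions: t-BuLi (2.2 equiv), THF, −78 to −40 °C; then 7, HMPA, −78 °C to rt
Reagents that add atoms: none
Why: A second lithiation at the same, now tertiary, doubly allylic carbon (the alkoxide takes the first equivalent of base) and C-alkylation with the allylic bromide build the future quaternary C5; the ring keeps its mirror plane, so no new stereocentre arises.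

Step 9
Reactants: 11 (2S)-1-[1-(chain)-2,6-dimethoxycyclohexa-2,5-dien-1-yl]propan-2-ol
Product: 12 1-[1-(chain)-2,6-dimethoxycyclohexa-2,5-dien-1-yl]propan-2-one
Conditions: SO3·pyridine, DMSO, Et3N, CH2Cl2, 0 °C
Reagents that add atoms: none
Why: Parikh–Doering oxidation runs under basic conditions, so the secondary alcohol should become the methyl ketone without hydrolysis of the two acid-labile enol ethers.

Step 10
Reactants: 12 1-[1-(chain)-2,6-dimethoxycyclohexa-2,5-dien-1-yl]propan-2-one
Product: 14 1-diazo-3-[1-(chain)-2,6-dimethoxycyclohexa-2,5-dien-1-yl]propan-2-one, via trifluoroacetyl diketone 13 (not isolated)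
Conditions: LiHMDS, THF, −78 °C; CF3CO2CH2CF3; then MsN3, Et3N, H2O, MeCN, rt
Reagents that add atoms: methanesulfonyl azide, CS(=O)(=O)N=[N+]=[N-]
Why: Detrifluoroacetylative diazo transfer, in which the kinetic enolate forms at the methyl group (the other α-carbon is neopentyl), Claisen acylation gives 13, and Regitz-type transfer with loss of the trifluoroacetyl group gives the diazomethyl ketone.

Step 11
Reactants: 14 1-diazo-3-[1-(chain)-2,6-dimethoxycyclohexa-2,5-dien-1-yl]propan-2-one
Product: 15 methoxycyclopropyl ketone tricycle: 4,9-dimethoxy-5-(chain)bicyclo[3.3.1]non-3-en-7-one with an extra C8–C9 bond, cyclopropane C1/C8/C9 cis-fused, configuration as in the SMILES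
Conditions: (CuOTf)2·C6H6 (5 mol %, monovalent copper), 2,2-bis[(4S)-4-tert-butyl-4,5-dihydrooxazol-2-yl]propane (12 mol %), toluene, slow addition of 14, rt to 50 °C
Reagents that add atoms: none
Why: The ligated monovalent copper triflate decomposes the diazo ketone to an electrophilic copper carbene at C8, which adds to one methoxy-bearing ring alkene (C9=C1) in a concerted but asynchronous [2+1] step, bonding first to the unsubstituted, nucleophilic C1 while the charge developing at C9 is held by its methoxy group. The closest known reaction type is the catalytic asymmetric intramolecular cyclopropanation of diazomethyl ketones onto the enol ethers of 6,6-disubstituted 1,5-dimethoxycyclohexa-1,4-dienes. Ring B (six-membered, C1–C8 bond) closes in a 6-endo sense and the cyclopentanone (C8–C9 bond) in a 5-exo sense, together the normal bicyclo[3.1.0]hexan-2-one mode of a 1-diazohex-5-en-2-one, and the cyclopropane is necessarily cis-fused. C5 becomes stereogenic through the choice between the two enol ethers, and C1, C8 and C9 follow from suprafacial addition on the face fixed by the tether, so all four centres depend on the ligand's discrimination of the two alkenes, since the distant silyloxy carbinol gives no useful bias. The step needs chemoselectivity for the enol ethers over the two trisubstituted chain alkenes and over C–H insertion, which the higher nucleophilicity of the enol ethers and the tether length should secure (the nearest chain alkene could only give a bicyclo[4.1.0] product), and group selectivity between the two enol ethers, which rests on the catalyst.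

Step 12
Reactants: 15 methoxycyclopropyl ketone tricycle
Product: 16 (1S,5S)-5-(chain)-4-methoxybicyclo[3.3.1]non-3-ene-7,9-dione
Conditions: p-TsOH·H2O (5 mol %), THF/H2O, 0 °C; NaHCO3 quench as soon as 15 is consumed
Reagents that add atoms: water, O
Why: Acid-induced opening of a donor–acceptor cyclopropane (retro-aldol-like heterolysis), in which protonation of the C7 ketone breaks only the C8–C9 bond between the methoxy donor carbon and the carbon α to the acceptor, water turns the C9 oxocarbenium ion into the ketone, and the remaining enol ether, hindered and inductively deactivated, should survive brief catalytic acid; C1 and C5 are untouched.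

Step 13
Reactants: 16 (1S,5S)-5-(chain)-4-methoxybicyclo[3.3.1]non-3-ene-7,9-dione
Product: 17 (1S,5S,8S)-5-(chain)-4-methoxy-8-methylbicyclo[3.3.1]non-3-ene-7,9-dione (methyl exo)
Conditions: LDA, THF, −78 °C; MeI, −78 to −40 °C
Reagents that add atoms: iodomethane, CI
Why: Kinetic enolate alkylation, in which LDA should remove the axial proton at C8 rather than at the neopentyl C6 beside the quaternary C5, and MeI enters from the exo face; the new C8 centre is of no consequence because it becomes quaternary in step 14.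

Step 14
Reactants: 17 (1S,5S,8S)-5-(chain)-4-methoxy-8-methylbicyclo[3.3.1]non-3-ene-7,9-dione
Product: 18 (1S,5S)-5-(chain)-4-methoxy-8,8-dimethylbicyclo[3.3.1]non-3-ene-7,9-dione
Conditions: t-BuOK, MeI, THF/t-BuOH, 0 °C to rt
Reagents that add atoms: iodomethane, CI
Why: Thermodynamic enolate alkylation, in which equilibrating alkoxide conditions favour the more substituted C7=C8 enolate while C6, neopentyl and flanked by the chain, is slow to alkylate, so the second methyl should enter at C8.

Step 15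
Reactants: 18 (1S,5S)-5-(chain)-4-methoxy-8,8-dimethylbicyclo[3.3.1]non-3-ene-7,9-dione
Product: 19 (1R,5S)-5-(chain)-4-methoxy-8,8-dimethylbicyclo[3.3.1]non-3-ene-2,7,9-trione
Conditions: Pd(OH)2/C (10 mol %, divalent palladium), t-BuOOH, K2CO3, CH2Cl2, 0 °C
Reagents that add atoms: tert-butyl hydroperoxide, CC(C)(C)OO
Why: Palladium-catalysed radical allylic oxidation with t-BuOOH, in which peroxyl radicals should abstract hydrogen at C2 because the resulting allyl radical is delocalised onto the methoxy-bearing C4, and the C2 peroxide collapses to the ketone of the vinylogous ester.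

Step 16
Reactants: 19 (1R,5S)-5-(chain)-4-methoxy-8,8-dimethylbicyclo[3.3.1]non-3-ene-2,7,9-trione
Product: 20 (1R,5S)-5-(chain)-4-methoxy-8,8-dimethyl-1-(3-methylbut-2-en-1-yl)bicyclo[3.3.1]non-3-ene-2,7,9-trione
Conditions: LDA (2.3 equiv), THF, −78 °C; prenyl bromide (1.1 equiv), −78 °C; cold NH4Cl quench
Reagents that add atoms: 1-bromo-3-methylbut-2-ene, CC(C)=CCBr
Why: Bridgehead lithiation–alkylation, in which excess LDA holds the C7 ketone as its enolate and removes the C1–H between the C2 and C9 carbonyls, and the bridgehead carbanion, the more reactive site of the dianion, takes up prenyl bromide with retention enforced by the cage.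

Step 17
Reactants: 20 (1R,5S)-5-(chain)-4-methoxy-8,8-dimethyl-1-(3-methylbut-2-en-1-yl)bicyclo[3.3.1]non-3-ene-2,7,9-trione
Product: 21 (1R,5S,7S)-5-(chain)-7-hydroxy-4-methoxy-8,8-dimethyl-1-(3-methylbut-2-en-1-yl)bicyclo[3.3.1]non-3-ene-2,9-dione (hydroxyl endo)
Conditions: NaBH4, MeOH/CH2Cl2, −40 °C
Reagents that add atoms: none
Why: Borohydride reduction of a ketone, in which the C9 carbonyl, now between two quaternary carbons, and the vinylogous ester carbonyl should be slower than the C7 ketone; hydride should come from the exo face and give mainly the endo alcohol, and either epimer serves because C7 becomes planar in step 19.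

Step 18
Reactants: 21 (1R,5S,7S)-7-hydroxy compound
Product: 22 O-[(1R,5S,7S)-5-(chain)-4-methoxy-8,8-dimethyl-1-(3-methylbut-2-en-1-yl)-2,9-dioxobicyclo[3.3.1]non-3-en-7-yl] S-methyl carbonodithioate
Conditions: NaH, imidazole (cat.), CS2, THF, 0 °C; then MeI, rt
Reagents that add atoms: carbon disulfide, S=C=S; iodomethane, CI
Why: Xanthate formation (alkoxide addition to CS2, then S-methylation) gives the usual Barton–McCombie-type radical precursor from a hindered secondary alcohol.

Step 19
Reactants: 22 C7 xanthate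
Product: 23 (1R,5S,7R)-7-allyl-5-(chain)-4-methoxy-8,8-dimethyl-1-(3-methylbut-2-en-1-yl)bicyclo[3.3.1]non-3-ene-2,9-dione (allyl exo)
Conditions: Bu3SnCH2CH=CH2 (excess), AIBN, benzene, 80 °C
Reagents that add atoms: allyltributylstannane, C=CC[Sn](CCCC)(CCCC)CCCC
Why: Keck radical allylation, in which the C7 radical should add to the stannane from the exo face because ring A (C3) covers the endo face, which sets C7 as R with the allyl group exo; cyclisation onto the C1 or C5 side chains would need a two-atom bridge between equatorial positions and is geometrically barred.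

Step 20
Reactants: 23 (1R,5S,7R)-7-allyl compound
Product: 24 (1R,5S,7R)-5-(chain)-4-methoxy-8,8-dimethyl-1,7-bis(3-methylbut-2-en-1-yl)bicyclo[3.3.1]non-3-ene-2,9-dione
Conditions: second-generation Grubbs catalyst RuCl2(=CHPh)(H2IMes)(PCy3) (5 mol %), 2-methylbut-2-ene/CH2Cl2, 40 °C
Reagents that add atoms: 2-methylbut-2-ene, CC=C(C)C
Why: Olefin cross-metathesis of the terminal alkene with 2-methylbut-2-ene, in which the trisubstituted alkenes already present are poor substrates and should be left alone.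

Step 21
Reactants: 25 3,4-dihydroxybenzoic acid
Product: 27 3,4-bis(TBS-oxy)benzoic acid, via tris-silyl ester 26 (not isolated)
Conditions: TBSCl (3.3 equiv), imidazole, DMF, rt; then AcOH/THF/H2O, rt
Reagents that add atoms: tert-butyldimethylsilyl chloride, CC(C)(C)[Si](C)(C)Cl
Why: Exhaustive silylation followed by selective hydrolysis of the labile silyl ester gives the acid with both phenols protected.

Step 22
Reactants: 27 3,4-bis(TBS-oxy)benzoic acid
Product: 28 3,4-bis(TBS-oxy)benzoyl chloride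
Conditions: (COCl)2, DMF (cat.), CH2Cl2, 0 °C to rt
Reagents that add atoms: oxalyl chloride, O=C(Cl)C(=O)Cl
Why: Acid chloride formation through the chloroiminium species from oxalyl chloride and DMF, under non-aqueous conditions that aryl silyl ethers tolerate.

Step 23
Reactants: 24 (1R,5S,7R)-1,7-diprenyl vinylogous ester; 28 3,4-bis(TBS-oxy)benzoyl chloride
Product: 29 (1S,5S,7R)-3-[3,4-bis(TBS-oxy)benzoyl]-5-(chain)-4-methoxy-8,8-dimethyl-1,7-bis(3-methylbut-2-en-1-yl)bicyclo[3.3.1]non-3-ene-2,9-dione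
Conditions: LiTMP, THF, −78 °C; then 28, −78 to −40 °C
Reagents that add atoms: none
Why: Vinylic lithiation of the β-methoxy enone at C3, the only acidified C–H left, directed by the flanking carbonyl and methoxy groups, followed by acylation of the vinyllithium with the aroyl chloride.

Step 24
Reactants: 29 tris-silyl ether
Product: 30 (1S,5S,7R)-3-(3,4-dihydroxybenzoyl)-5-[(2E,4S)-4-hydroxy-3,7-dimethylocta-2,6-dien-1-yl]-4-methoxy-8,8-dimethyl-1,7-bis(3-methylbut-2-en-1-yl)bicyclo[3.3.1]non-3-ene-2,9-dione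
Conditions: HF·pyridine, pyridine, THF, 0 °C to rt
Reagents that add atoms: none
Why: Buffered fluoride desilylation removes the two aryl silyl ethers and the allylic one, while the methyl vinylogous ester keeps the enol masked so that no cyclisation onto the prenyl groups can occur.

Step 25
Reactants: 30 triol methyl ether
Product: 31 CNP0142498.1, (1S,5S,7R)-3-(3,4-dihydroxybenzoyl)-4-hydroxy-5-[(2E,4S)-4-hydroxy-3,7-dimethylocta-2,6-dien-1-yl]-8,8-dimethyl-1,7-bis(3-methylbut-2-en-1-yl)bicyclo[3.3.1]non-3-ene-2,9-dione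
Conditions: LiCl, DMSO, 120 °C, argon; aq. citric acid work-up
Reagents that add atoms: none
Why: Krapcho-type nucleophilic demethylation (SN2 by chloride at the methyl group of the acyl-activated vinylogous ester) should free the enolised triketone without acid, which the prenyl groups and the allylic alcohol would not tolerate.

Compound list
1 | 6-methylhept-5-en-2-one | CC(=O)CCC=C(C)C | starting material
2 | (3S)-6-methyl-3-(N-phenylaminooxy)hept-5-en-2-one | CC(=O)[C@@H](ONc1ccccc1)CC=C(C)C | intermediate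
3 | (3S)-3-hydroxy-6-methylhept-5-en-2-one | CC(=O)[C@@H](O)CC=C(C)C | intermediate
4 | (3S)-3-(TBS-oxy)-6-methylhept-5-en-2-one | CC(=O)[C@@H](O[Si](C)(C)C(C)(C)C)CC=C(C)C | intermediate
5 | ethyl (2E,4S)-4-(TBS-oxy)-3,7-dimethylocta-2,6-dienoate | CCOC(=O)/C=C(\C)[C@@H](O[Si](C)(C)C(C)(C)C)CC=C(C)C | intermediate
6 | (2E,4S)-4-(TBS-oxy)-3,7-dimethylocta-2,6-dien-1-ol | OC/C=C(\C)[C@@H](O[Si](C)(C)C(C)(C)C)CC=C(C)C | intermediate
7 | (2E,4S)-1-bromo-4-(TBS-oxy)-3,7-dimethylocta-2,6-diene | BrC/C=C(\C)[C@@H](O[Si](C)(C)C(C)(C)C)CC=C(C)C | intermediate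
8 | 1,5-dimethoxycyclohexa-1,4-diene | COC1=CCC=C(OC)C1 | starting material
9 | (S)-2-methyloxirane | C[C@H]1CO1 | starting material
10 | (2S)-1-(2,6-dimethoxycyclohexa-2,5-dien-1-yl)propan-2-ol | COC1=CCC=C(OC)C1C[C@H](C)O | intermediate
11 | (2S)-1-[1-(chain)-2,6-dimethoxycyclohexa-2,5-dien-1-yl]propan-2-ol | COC1=CCC=C(OC)C1(C/C=C(\C)[C@@H](O[Si](C)(C)C(C)(C)C)CC=C(C)C)C[C@H](C)O | intermediate
12 | 1-[1-(chain)-2,6-dimethoxycyclohexa-2,5-dien-1-yl]propan-2-one | COC1=CCC=C(OC)C1(C/C=C(\C)[C@@H](O[Si](C)(C)C(C)(C)C)CC=C(C)C)CC(C)=O | intermediate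
13 | 1,1,1-trifluoro-5-[1-(chain)-2,6-dimethoxycyclohexa-2,5-dien-1-yl]pentane-2,4-dione | COC1=CCC=C(OC)C1(C/C=C(\C)[C@@H](O[Si](C)(C)C(C)(C)C)CC=C(C)C)CC(=O)CC(=O)C(F)(F)F | intermediate
14 | 1-diazo-3-[1-(chain)-2,6-dimethoxycyclohexa-2,5-dien-1-yl]propan-2-one (key-step precursor) | COC1=CCC=C(OC)C1(C/C=C(\C)[C@@H](O[Si](C)(C)C(C)(C)C)CC=C(C)C)CC(=O)C=[N+]=[N-] | intermediate
15 | methoxycyclopropyl ketone tricycle (4,9-dimethoxy-5-(chain)bicyclo[3.3.1]non-3-en-7-one with extra C8–C9 bond; key-step product) | COC1=CC[C@H]2[C@H]3C(=O)C[C@]1(C/C=C(\C)[C@@H](O[Si](C)(C)C(C)(C)C)CC=C(C)C)[C@@]23OC | intermediate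
16 | (1S,5S)-5-(chain)-4-methoxybicyclo[3.3.1]non-3-ene-7,9-dione | COC1=CC[C@H]2CC(=O)C[C@]1(C/C=C(\C)[C@@H](O[Si](C)(C)C(C)(C)C)CC=C(C)C)C2=O | intermediate
17 | (1S,5S,8S)-5-(chain)-4-methoxy-8-methylbicyclo[3.3.1]non-3-ene-7,9-dione | COC1=CC[C@H]2[C@H](C)C(=O)C[C@]1(C/C=C(\C)[C@@H](O[Si](C)(C)C(C)(C)C)CC=C(C)C)C2=O | intermediate
18 | (1S,5S)-5-(chain)-4-methoxy-8,8-dimethylbicyclo[3.3.1]non-3-ene-7,9-dione | COC1=CC[C@H]2C(C)(C)C(=O)C[C@]1(C/C=C(\C)[C@@H](O[Si](C)(C)C(C)(C)C)CC=C(C)C)C2=O | intermediate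
19 | (1R,5S)-5-(chain)-4-methoxy-8,8-dimethylbicyclo[3.3.1]non-3-ene-2,7,9-trione | COC1=CC(=O)[C@H]2C(C)(C)C(=O)C[C@]1(C/C=C(\C)[C@@H](O[Si](C)(C)C(C)(C)C)CC=C(C)C)C2=O | intermediate
20 | (1R,5S)-5-(chain)-4-methoxy-8,8-dimethyl-1-(3-methylbut-2-en-1-yl)bicyclo[3.3.1]non-3-ene-2,7,9-trione | COC1=CC(=O)[C@@]2(CC=C(C)C)C(C)(C)C(=O)C[C@]1(C/C=C(\C)[C@@H](O[Si](C)(C)C(C)(C)C)CC=C(C)C)C2=O | intermediate
21 | (1R,5S,7S)-5-(chain)-7-hydroxy-4-methoxy-8,8-dimethyl-1-(3-methylbut-2-en-1-yl)bicyclo[3.3.1]non-3-ene-2,9-dione | COC1=CC(=O)[C@@]2(CC=C(C)C)C(C)(C)[C@@H](O)C[C@]1(C/C=C(\C)[C@@H](O[Si](C)(C)C(C)(C)C)CC=C(C)C)C2=O | intermediate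
22 | O-[(1R,5S,7S)-5-(chain)-4-methoxy-8,8-dimethyl-1-(3-methylbut-2-en-1-yl)-2,9-dioxobicyclo[3.3.1]non-3-en-7-yl] S-methyl carbonodithioate | COC1=CC(=O)[C@@]2(CC=C(C)C)C(C)(C)[C@@H](OC(=S)SC)C[C@]1(C/C=C(\C)[C@@H](O[Si](C)(C)C(C)(C)C)CC=C(C)C)C2=O | intermediate
23 | (1R,5S,7R)-7-allyl-5-(chain)-4-methoxy-8,8-dimethyl-1-(3-methylbut-2-en-1-yl)bicyclo[3.3.1]non-3-ene-2,9-dione | COC1=CC(=O)[C@@]2(CC=C(C)C)C(C)(C)[C@H](CC=C)C[C@]1(C/C=C(\C)[C@@H](O[Si](C)(C)C(C)(C)C)CC=C(C)C)C2=O | intermediate
24 | (1R,5S,7R)-5-(chain)-4-methoxy-8,8-dimethyl-1,7-bis(3-methylbut-2-en-1-yl)bicyclo[3.3.1]non-3-ene-2,9-dione | COC1=CC(=O)[C@@]2(CC=C(C)C)C(C)(C)[C@H](CC=C(C)C)C[C@]1(C/C=C(\C)[C@@H](O[Si](C)(C)C(C)(C)C)CC=C(C)C)C2=O | intermediate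
25 | 3,4-dihydroxybenzoic acid | OC(=O)c1ccc(O)c(O)c1 | starting material
26 | tert-butyldimethylsilyl 3,4-bis(TBS-oxy)benzoate | CC(C)(C)[Si](C)(C)OC(=O)c1ccc(O[Si](C)(C)C(C)(C)C)c(O[Si](C)(C)C(C)(C)C)c1 | intermediate
27 | 3,4-bis(TBS-oxy)benzoic acid | OC(=O)c1ccc(O[Si](C)(C)C(C)(C)C)c(O[Si](C)(C)C(C)(C)C)c1 | intermediate
28 | 3,4-bis(TBS-oxy)benzoyl chloride | ClC(=O)c1ccc(O[Si](C)(C)C(C)(C)C)c(O[Si](C)(C)C(C)(C)C)c1 | intermediate
29 | (1S,5S,7R)-3-[3,4-bis(TBS-oxy)benzoyl]-5-(chain)-4-methoxy-8,8-dimethyl-1,7-bis(3-methylbut-2-en-1-yl)bicyclo[3.3.1]non-3-ene-2,9-dione | COC1=C(C(=O)c3ccc(O[Si](C)(C)C(C)(C)C)c(O[Si](C)(C)C(C)(C)C)c3)C(=O)[C@@]2(CC=C(C)C)C(C)(C)[C@H](CC=C(C)C)C[C@]1(C/C=C(\C)[C@@H](O[Si](C)(C)C(C)(C)C)CC=C(C)C)C2=O | intermediate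
30 | (1S,5S,7R)-3-(3,4-dihydroxybenzoyl)-5-[(2E,4S)-4-hydroxy-3,7-dimethylocta-2,6-dien-1-yl]-4-methoxy-8,8-dimethyl-1,7-bis(3-methylbut-2-en-1-yl)bicyclo[3.3.1]non-3-ene-2,9-dione | COC1=C(C(=O)c3ccc(O)c(O)c3)C(=O)[C@@]2(CC=C(C)C)C(C)(C)[C@H](CC=C(C)C)C[C@]1(C/C=C(\C)[C@@H](O)CC=C(C)C)C2=O | intermediate
31 | CNP0142498.1, (1S,5S,7R)-3-(3,4-dihydroxybenzoyl)-4-hydroxy-5-[(2E,4S)-4-hydroxy-3,7-dimethylocta-2,6-dien-1-yl]-8,8-dimethyl-1,7-bis(3-methylbut-2-en-1-yl)bicyclo[3.3.1]non-3-ene-2,9-dione | CC(C)=CC[C@@H]1C[C@]2(C/C=C(\C)[C@@H](O)CC=C(C)C)C(=O)[C@@](CC=C(C)C)(C(=O)C(C(=O)c3ccc(O)c(O)c3)=C2O)C1(C)C | target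

Total step count: 25.
Longest linear sequence: 22 steps (steps 1–6, 8–20, 23–25).

Steps most likely to fail

1. Step 15 (C2 oxidation). What may go wrong: loss of chemoselectivity in the hydrogen abstraction, with attack at the allylic C–H bonds of the chain (above all the silyloxy-bearing one), or oxidative degradation of the enol ether. The fallback sets out from 18 and returns at 19. DDQ in wet CH2Cl2 takes hydride from C2 of the enol ether, the best hydride donor in the molecule, and water collapses the methoxyallyl cation to the enone 5-(chain)-8,8-dimethylbicyclo[3.3.1]non-2-ene-4,7,9-trione F1. A Tsuji–Wacker oxidation of this enone (Na2PdCl4, t-BuOOH, AcOH/H2O, 50 °C) places oxygen on the β-carbon C2 and should give the enolised 2,4-dione 5-(chain)-4-hydroxy-8,8-dimethylbicyclo[3.3.1]non-3-ene-2,7,9-trione F2. O-Methylation (Me2SO4, K2CO3, acetone) then gives 19, which is separated from its regioisomer 5-(chain)-2-methoxy-8,8-dimethylbicyclo[3.3.1]non-2-ene-4,7,9-trione F3; the latter is hydrolysed back to F2 with LiOH and recycled.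

2. Step 14 (second C8 methyl). What may go wrong: loss of regiocontrol once C8 carries one methyl, with enolisation and alkylation drifting to C6 or running on to a third methylation. The fallback sets out from 16 and returns at 18, replacing deprotonation by a regiospecific enolate from conjugate reduction. The kinetic enolate of 16 (LDA, −78 °C) is trapped with CH2=NMe2 iodide (Eschenmoser's salt) to give the Mannich base 8-(dimethylaminomethyl)-5-(chain)-4-methoxybicyclo[3.3.1]non-3-ene-7,9-dione F4. MeI gives the trimethylammonium iodide of the same skeleton F5, which loses trimethylamine with NaHCO3 to give 5-(chain)-4-methoxy-8-methylidenebicyclo[3.3.1]non-3-ene-7,9-dione F6. LiBH(s-Bu)3 at −78 °C adds hydride to the methylidene carbon, and MeI alkylates the resulting C7=C8 lithium enolate at C8, which gives 18.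

3. Step 17 (C7 reduction). What may go wrong: loss of chemoselectivity between the C7 and C9 carbonyls, with hydride attack at the bridging ketone from the open ring A side. The fallback sets out from 20 and returns at 23, giving up selectivity in the reduction and differentiating the two carbinols afterwards. Excess NaBH4 reduces both ketones to the diol 5-(chain)-7,9-dihydroxy-4-methoxy-8,8-dimethyl-1-(3-methylbut-2-en-1-yl)bicyclo[3.3.1]non-3-en-2-one F7. One equivalent of NaH with CS2 and MeI should form the xanthate only at C7, because the C9 carbinol lies between two quaternary carbons, which gives the C7 mono-xanthate of this diol F8. Radical allylation as in step 19 gives 7-allyl-5-(chain)-9-hydroxy-4-methoxy-8,8-dimethyl-1-(3-methylbut-2-en-1-yl)bicyclo[3.3.1]non-3-en-2-one F9, and Dess–Martin periodinane re-oxidises the C9 carbinol to give 23.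

Further compounds
F1 | step 15 | 5-(chain)-8,8-dimethylbicyclo[3.3.1]non-2-ene-4,7,9-trione | O=C1C=C[C@H]2C(C)(C)C(=O)C[C@]1(C/C=C(\C)[C@@H](O[Si](C)(C)C(C)(C)C)CC=C(C)C)C2=O
F2 | step 15 | 5-(chain)-4-hydroxy-8,8-dimethylbicyclo[3.3.1]non-3-ene-2,7,9-trione | OC1=CC(=O)[C@H]2C(C)(C)C(=O)C[C@]1(C/C=C(\C)[C@@H](O[Si](C)(C)C(C)(C)C)CC=C(C)C)C2=O
F3 | step 15 | 5-(chain)-2-methoxy-8,8-dimethylbicyclo[3.3.1]non-2-ene-4,7,9-trione | O=C1C=C(OC)[C@H]2C(C)(C)C(=O)C[C@]1(C/C=C(\C)[C@@H](O[Si](C)(C)C(C)(C)C)CC=C(C)C)C2=O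
F4 | step 14 | 8-(dimethylaminomethyl)-5-(chain)-4-methoxybicyclo[3.3.1]non-3-ene-7,9-dione | COC1=CC[C@H]2[C@H](CN(C)C)C(=O)C[C@]1(C/C=C(\C)[C@@H](O[Si](C)(C)C(C)(C)C)CC=C(C)C)C2=O
F5 | step 14 | [5-(chain)-4-methoxy-7,9-dioxobicyclo[3.3.1]non-3-en-8-yl]methyl-trimethylammonium iodide | COC1=CC[C@H]2[C@H](C[N+](C)(C)C)C(=O)C[C@]1(C/C=C(\C)[C@@H](O[Si](C)(C)C(C)(C)C)CC=C(C)C)C2=O.[I-]
F6 | step 14 | 5-(chain)-4-methoxy-8-methylidenebicyclo[3.3.1]non-3-ene-7,9-dione | COC1=CC[C@H]2C(=C)C(=O)C[C@]1(C/C=C(\C)[C@@H](O[Si](C)(C)C(C)(C)C)CC=C(C)C)C2=O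
F7 | step 17 | 5-(chain)-7,9-dihydroxy-4-methoxy-8,8-dimethyl-1-(3-methylbut-2-en-1-yl)bicyclo[3.3.1]non-3-en-2-one | COC1=CC(=O)[C@@]2(CC=C(C)C)C(C)(C)[C@@H](O)C[C@]1(C/C=C(\C)[C@@H](O[Si](C)(C)C(C)(C)C)CC=C(C)C)[C@@H]2O
F8 | step 17 | O-[5-(chain)-9-hydroxy-4-methoxy-8,8-dimethyl-1-(3-methylbut-2-en-1-yl)-2-oxobicyclo[3.3.1]non-3-en-7-yl] S-methyl carbonodithioate | COC1=CC(=O)[C@@]2(CC=C(C)C)C(C)(C)[C@@H](OC(=S)SC)C[C@]1(C/C=C(\C)[C@@H](O[Si](C)(C)C(C)(C)C)CC=C(C)C)[C@@H]2O
F9 | step 17 | 7-allyl-5-(chain)-9-hydroxy-4-methoxy-8,8-dimethyl-1-(3-methylbut-2-en-1-yl)bicyclo[3.3.1]non-3-en-2-one | COC1=CC(=O)[C@@]2(CC=C(C)C)C(C)(C)[C@H](CC=C)C[C@]1(C/C=C(\C)[C@@H](O[Si](C)(C)C(C)(C)C)CC=C(C)C)[C@@H]2O
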